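**Retrosynthetic overview**
- The route rests on ring B (C1'–C6'): oxygens at C2' and C5' are para, a third oxygen sits at C4', and the C1'–C3 bond to ring C is ortho to the C2' oxygen. This is the pattern a methoxy(alkenyl)carbene, a terminal alkyne and CO give, so ring B is built by Dötz benzannulation on a 3-ethynylchromone.
- The C6 prenyl group is disconnected to a 7-O-(1,1-dimethylallyl) ether (Claisen shift; C8 is blocked by OMe).
- The 3-ethynylchromone comes from the 3-iodochromone (Sonogashira), which comes from the enaminone of a ring A 2-hydroxyacetophenone; its C8 oxygen is installed by formylation and Baeyer–Villiger oxidation of 2,4,6-trihydroxyacetophenone.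
- Ring order: ring A is bought, ring C is closed in step 6, ring B is built in step 10.

Key step: step 10

Remark: in the SMILES, CO ligands on chromium are drawn as Cr=C=O, and the arene–Cr(CO)3 complex 18 is drawn as two dot-joined parts because η6 bonding cannot be drawn.

**Route**

Step 1
Reactants: 1 1-(2,4,6-trihydroxyphenyl)ethan-1-one
Product: 3 3-acetyl-2,4,6-trihydroxybenzaldehyde, via aryl iminium chloride 2 (not isolated)
Conditions: POCl3 (1.1 equiv), DMF, EtOAc, 0 °C to rt; then H2O, 60 °C
Reagents that add atoms: N,N-dimethylformamide, CN(C)C=O; water, O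
Why: Vilsmeier–Haack formylation of the strongly nucleophilic phloroglucinol ring should be much faster at low temperature than attack at the acetyl methyl, and the two free ring positions are equivalent, so one aldehyde is expected.

Step 2
Reactants: 3 3-acetyl-2,4,6-trihydroxybenzaldehyde
Product: 4 3-acetyl-4,6-bis(benzyloxy)-2-hydroxybenzaldehyde
Conditions: BnBr (2.1 equiv), K2CO3 (2.2 equiv), DMF, 0 °C to rt
Reagents that add atoms: benzyl bromide, BrCc1ccccc1
Why: Williamson benzylation should take the two hydroxyls that are each para to one carbonyl, because the hydroxyl flanked by both carbonyl groups is the most hindered and is held in hydrogen bonds.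

Step 3
Reactants: 4 3-acetyl-4,6-bis(benzyloxy)-2-hydroxybenzaldehyde
Product: 6 1-[4,6-bis(benzyloxy)-2,3-dihydroxyphenyl]ethan-1-one, via aryl formate 5 (not isolated)
Conditions: mCPBA (1.1 equiv), CH2Cl2, 0 °C to rt; aq. NaHCO3 wash; then K2CO3 (cat.), MeOH, 0 °C, argon
Reagents that add atoms: 3-chloroperoxybenzoic acid, OOC(=O)c1cccc(Cl)c1
Why: Baeyer–Villiger (Dakin-type) oxidation with aryl migration is fast for a 2,4,6-trioxygenated benzaldehyde and slow for the aryl methyl ketone, and the formate is then removed by mild methanolysis.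

Step 4
Reactants: 6 1-[4,6-bis(benzyloxy)-2,3-dihydroxyphenyl]ethan-1-one
Product: 7 1-[4,6-bis(benzyloxy)-2-hydroxy-3-methoxyphenyl]ethan-1-one
Conditions: MeI (1.05 equiv), K2CO3 (1.1 equiv), acetone, rt to 40 °C
Reagents that add atoms: iodomethane, CI
Why: In this selective Williamson methylation the 2-hydroxyl is chelated to the acetyl carbonyl and is a poor nucleophile, so one equivalent of MeI should methylate the 3-hydroxyl only.

Step 5
Reactants: 7 1-[4,6-bis(benzyloxy)-2-hydroxy-3-methoxyphenyl]ethan-1-one
Product: 8 (E)-1-[4,6-bis(benzyloxy)-2-hydroxy-3-methoxyphenyl]-3-(dimethylamino)prop-2-en-1-one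
Conditions: DMF-DMA, toluene, 95 °C
Reagents that add atoms: N,N-dimethylformamide dimethyl acetal, COC(OC)N(C)C
Why: Condensation of the acetyl methyl group with the amide acetal is the standard entry to 2-hydroxyaryl enaminones, and the E isomer is the stable one.

Step 6
Reactants: 8 (E)-1-[4,6-bis(benzyloxy)-2-hydroxy-3-methoxyphenyl]-3-(dimethylamino)prop-2-en-1-one
Product: 9 5,7-bis(benzyloxy)-3-iodo-8-methoxy-4H-chromen-4-one
Conditions: I2 (1.5 equiv), CHCl3, rt
Reagents that add atoms: iodine, II
Why: Iodine-induced cyclization of the enaminone (iodination at the α-carbon, attack of the phenol on the iminium carbon, loss of dimethylamine) closes ring C and places iodine on C3, a standard 3-iodochromone synthesis.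

Step 7
Reactants: 9 5,7-bis(benzyloxy)-3-iodo-8-methoxy-4H-chromen-4-one; 10 trimethylsilylacetylene
Product: 11 5,7-bis(benzyloxy)-8-methoxy-3-[(trimethylsilyl)ethynyl]-4H-chromen-4-one
Conditions: 10 (1.5 equiv), PdCl2(PPh3)2 (3 mol %), CuI (5 mol %), Et3N, THF, rt
Reagents that add atoms: none
Why: Sonogashira coupling of 3-iodochromones is well established, and a tertiary amine base avoids the ring opening that secondary amines cause at C2.

Step 8
Reactants: 11 5,7-bis(benzyloxy)-8-methoxy-3-[(trimethylsilyl)ethynyl]-4H-chromen-4-one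
Product: 12 5,7-bis(benzyloxy)-3-ethynyl-8-methoxy-4H-chromen-4-one
Conditions: TBAF, AcOH (1:1), THF, 0 °C
Reagents that add atoms: none
Why: Fluoride-mediated protodesilylation of the alkynylsilane, buffered with acetic acid, should spare the base-sensitive C2 position of the chromone.

Step 9
Reactants: 13 methyl vinyl ether; 14 chromium hexacarbonyl Cr(CO)6
Product: 17 pentacarbonyl[methoxy(1-methoxyethenyl)methylidene]chromium, via 1-methoxyvinyllithium 15 (not isolated), via lithium acylchromate 16 (not isolated)
Conditions: 13, t-BuLi, THF, −78 to 0 °C; then Cr(CO)6, THF, 0 °C to rt; then Me3OBF4, CH2Cl2/H2O, 0 °C; used freshly prepared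
Reagents that add atoms: trimethyloxonium tetrafluoroborate, C[O+](C)C.F[B-](F)(F)F
Why: This is the Fischer carbene synthesis, in which α-lithiated methyl vinyl ether adds to a CO ligand of Cr(CO)6 and the acylate oxygen is methylated by the hard oxonium salt.

Step 10
Reactants: 12 5,7-bis(benzyloxy)-3-ethynyl-8-methoxy-4H-chromen-4-one; 17 pentacarbonyl[methoxy(1-methoxyethenyl)methylidene]chromium
Product: 19 5,7-bis(benzyloxy)-3-(2-hydroxy-4,5-dimethoxyphenyl)-8-methoxy-4H-chromen-4-one, via tricarbonylchromium arene complex 18 (not isolated)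
Conditions: 17 (1.5 equiv), THF (0.05 M), 55 °C, argon; then air, Et2O/MeCN, rt
Reagents that add atoms: none
Why: Thermal loss of one CO from 17 frees a site on zerovalent chromium, the alkyne of 12 inserts into the Cr=C bond with its chromonyl-bearing carbon remote from the carbene carbon (C5'–C6' bond), CO inserts into the new vinylcarbene (C1'–C2' bond) to give a metal-bound dienylketene, and electrocyclization onto the vinyl CH2 (C2'–C3' bond) followed by tautomerization should give the phenol as its Cr(CO)3 complex 18, which air demetalates. The closest known reaction type is the Dötz benzannulation of methoxy(alkenyl)carbene complexes of chromium with terminal alkynes to 4-methoxyphenols, including alkenyl groups that carry an α-alkoxy substituent such as 2-dihydropyranyl. Ring B closes by a 6π-electrocyclic closure of the dienylketene, and no stereocenter is formed. The step needs regioselective alkyne insertion so that ring C ends ortho to the new hydroxyl, and the large steric difference between H and the chromon-3-yl group of the terminal alkyne should secure this, since the bulkier end avoids the carbene ligand. It also needs CO insertion to win over cyclopentannulation, which an alkenyl (not aryl) carbene ligand, chromium as the metal and THF as donor solvent favour. The benzyl ethers, the chromone carbonyl and the C2=C3 enol ether bond should be spectators under these neutral conditions.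

Step 11
Reactants: 19 5,7-bis(benzyloxy)-3-(2-hydroxy-4,5-dimethoxyphenyl)-8-methoxy-4H-chromen-4-one
Product: 20 5,7-bis(benzyloxy)-8-methoxy-3-(2,4,5-trimethoxyphenyl)-4H-chromen-4-one
Conditions: MeI, K2CO3, acetone, reflux
Reagents that add atoms: iodomethane, CI
Why: Williamson methylation of the only free phenol should proceed cleanly, and K2CO3 in acetone is mild enough for the isoflavone ring.

Step 12
Reactants: 20 5,7-bis(benzyloxy)-8-methoxy-3-(2,4,5-trimethoxyphenyl)-4H-chromen-4-one
Product: 21 5,7-dihydroxy-8-methoxy-3-(2,4,5-trimethoxyphenyl)-4H-chromen-4-one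
Conditions: H2 (1 atm), Pd/C, EtOAc/MeOH, rt
Reagents that add atoms: none
Why: Hydrogenolysis of aryl benzyl ethers is faster than reduction of the tetrasubstituted, conjugated C2=C3 bond of an isoflavone, provided the reaction is stopped at full debenzylation.

Step 13
Reactants: 21 5,7-dihydroxy-8-methoxy-3-(2,4,5-trimethoxyphenyl)-4H-chromen-4-one; 22 3-chloro-3-methylbut-1-yne
Product: 23 5-hydroxy-8-methoxy-7-[(2-methylbut-3-yn-2-yl)oxy]-3-(2,4,5-trimethoxyphenyl)-4H-chromen-4-one
Conditions: 22, K2CO3, KI, CuI (cat.), acetone, 55 °C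
Reagents that add atoms: none
Why: Copper-catalysed propargylic O-alkylation should take the acidic 7-hydroxyl, while the 5-hydroxyl is chelated to the C4 carbonyl and stays free.

Step 14
Reactants: 23 5-hydroxy-8-methoxy-7-[(2-methylbut-3-yn-2-yl)oxy]-3-(2,4,5-trimethoxyphenyl)-4H-chromen-4-one
Product: 24 5-hydroxy-8-methoxy-7-[(2-methylbut-3-en-2-yl)oxy]-3-(2,4,5-trimethoxyphenyl)-4H-chromen-4-one
Conditions: H2 (1 atm), Pd/CaCO3 poisoned with Pb(OAc)2, quinoline, EtOAc, rt
Reagents that add atoms: none
Why: Semihydrogenation of the terminal alkyne over poisoned palladium should stop at the alkene and leave the chromone double bond untouched.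

Step 15
Reactants: 24 5-hydroxy-8-methoxy-7-[(2-methylbut-3-en-2-yl)oxy]-3-(2,4,5-trimethoxyphenyl)-4H-chromen-4-one
Product: 26 6-prenylisocaviunin, via C6 cyclohexadienone 25 (not isolated)
Conditions: PhNEt2, 130 °C, argon
Reagents that add atoms: none
Why: Aromatic Claisen rearrangement ([3,3] shift with allyl inversion) should deliver the prenyl group to C6, the only free ortho position because C8 carries OMe, and the basic solvent should suppress acid-induced chroman formation.

**Compound list**
1 | 1-(2,4,6-trihydroxyphenyl)ethan-1-one | CC(=O)c1c(O)cc(O)cc1O | starting material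
2 | [(3-acetyl-2,4,6-trihydroxyphenyl)methylidene]dimethyliminium chloride | CC(=O)c1c(O)c(C=[N+](C)C)c(O)cc1O.[Cl-] | intermediate
3 | 3-acetyl-2,4,6-trihydroxybenzaldehyde | CC(=O)c1c(O)c(C=O)c(O)cc1O | intermediate
4 | 3-acetyl-4,6-bis(benzyloxy)-2-hydroxybenzaldehyde | CC(=O)c1c(O)c(C=O)c(OCc2ccccc2)cc1OCc1ccccc1 | intermediate
5 | 3-acetyl-4,6-bis(benzyloxy)-2-hydroxyphenyl formate | CC(=O)c1c(O)c(OC=O)c(OCc2ccccc2)cc1OCc1ccccc1 | intermediate
6 | 1-[4,6-bis(benzyloxy)-2,3-dihydroxyphenyl]ethan-1-one | CC(=O)c1c(O)c(O)c(OCc2ccccc2)cc1OCc1ccccc1 | intermediate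
7 | 1-[4,6-bis(benzyloxy)-2-hydroxy-3-methoxyphenyl]ethan-1-one | CC(=O)c1c(O)c(OC)c(OCc2ccccc2)cc1OCc1ccccc1 | intermediate
8 | (E)-1-[4,6-bis(benzyloxy)-2-hydroxy-3-methoxyphenyl]-3-(dimethylamino)prop-2-en-1-one | CN(C)/C=C/C(=O)c1c(O)c(OC)c(OCc2ccccc2)cc1OCc1ccccc1 | intermediate
9 | 5,7-bis(benzyloxy)-3-iodo-8-methoxy-4H-chromen-4-one | COc1c(OCc2ccccc2)cc(OCc2ccccc2)c2c(=O)c(I)coc12 | intermediate
10 | trimethylsilylacetylene | C#C[Si](C)(C)C | starting material
11 | 5,7-bis(benzyloxy)-8-methoxy-3-[(trimethylsilyl)ethynyl]-4H-chromen-4-one | COc1c(OCc2ccccc2)cc(OCc2ccccc2)c2c(=O)c(C#C[Si](C)(C)C)coc12 | intermediate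
12 | 5,7-bis(benzyloxy)-3-ethynyl-8-methoxy-4H-chromen-4-one | COc1c(OCc2ccccc2)cc(OCc2ccccc2)c2c(=O)c(C#C)coc12 | intermediate
13 | methyl vinyl ether | COC=C | starting material
14 | chromium hexacarbonyl Cr(CO)6 | O=C=[Cr](=C=O)(=C=O)(=C=O)(=C=O)=C=O | starting material
15 | 1-methoxyvinyllithium | [Li]C(=C)OC | intermediate
16 | lithium pentacarbonyl(2-methoxyprop-2-enoyl)chromate | [Li+].[O-]C(C(OC)=C)=[Cr](=C=O)(=C=O)(=C=O)(=C=O)=C=O | intermediate
17 | pentacarbonyl[methoxy(1-methoxyethenyl)methylidene]chromium | COC(C(OC)=C)=[Cr](=C=O)(=C=O)(=C=O)(=C=O)=C=O | intermediate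
18 | tricarbonylchromium complex of phenol 19 (Cr(CO)3 η6-bound to ring B) | COc1cc(O)c(-c2coc3c(OC)c(OCc4ccccc4)cc(OCc4ccccc4)c3c2=O)cc1OC.O=C=[Cr](=C=O)=C=O | intermediate
19 | 5,7-bis(benzyloxy)-3-(2-hydroxy-4,5-dimethoxyphenyl)-8-methoxy-4H-chromen-4-one | COc1cc(O)c(-c2coc3c(OC)c(OCc4ccccc4)cc(OCc4ccccc4)c3c2=O)cc1OC | intermediate
20 | 5,7-bis(benzyloxy)-8-methoxy-3-(2,4,5-trimethoxyphenyl)-4H-chromen-4-one | COc1cc(OC)c(-c2coc3c(OC)c(OCc4ccccc4)cc(OCc4ccccc4)c3c2=O)cc1OC | intermediate
21 | 5,7-dihydroxy-8-methoxy-3-(2,4,5-trimethoxyphenyl)-4H-chromen-4-one | COc1cc(OC)c(-c2coc3c(OC)c(O)cc(O)c3c2=O)cc1OC | intermediate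
22 | 3-chloro-3-methylbut-1-yne | CC(C)(Cl)C#C | starting material
23 | 5-hydroxy-8-methoxy-7-[(2-methylbut-3-yn-2-yl)oxy]-3-(2,4,5-trimethoxyphenyl)-4H-chromen-4-one | COc1cc(OC)c(-c2coc3c(OC)c(OC(C)(C)C#C)cc(O)c3c2=O)cc1OC | intermediate
24 | 5-hydroxy-8-methoxy-7-[(2-methylbut-3-en-2-yl)oxy]-3-(2,4,5-trimethoxyphenyl)-4H-chromen-4-one | COc1cc(OC)c(-c2coc3c(OC)c(OC(C)(C)C=C)cc(O)c3c2=O)cc1OC | intermediate
25 | 5-hydroxy-8-methoxy-6-(3-methylbut-2-en-1-yl)-3-(2,4,5-trimethoxyphenyl)-4H-chromene-4,7(6H)-dione (racemic at C6) | COc1cc(OC)c(C2=COC3=C(OC)C(=O)C(CC=C(C)C)C(O)=C3C2=O)cc1OC | intermediate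
26 | 6-prenylisocaviunin, 5,7-dihydroxy-8-methoxy-6-(3-methylbut-2-en-1-yl)-3-(2,4,5-trimethoxyphenyl)-4H-chromen-4-one | COc1cc(OC)c(-c2coc3c(OC)c(O)c(CC=C(C)C)c(O)c3c2=O)cc1OC | target

**Step count**
Total: 15 steps. Longest linear sequence: 14 steps (steps 1–8 and 10–15, from compound 1); step 9 is a one-step branch.

**Steps most likely to fail**

Step 10. The carbene complex may decompose thermally, or the vinylcarbene may cyclize without CO insertion, before the benzannulation is complete; the terminal alkyne may also oligomerize on chromium. The fallback sets out from 3-iodochromone 9 and forms the C3–C1' bond by Suzuki–Miyaura coupling with commercial 2,4,5-trimethoxyphenylboronic acid (Pd(PPh3)4, K2CO3, dioxane/H2O, 80 °C). It comes back to the route at compound 20, so steps 7–11 are bypassed; no new compound is made on this way (F0).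

Step 9. O-Methylation of the acylate may be incomplete, and the electron-poor enol ether complex may be lost during aqueous handling and chromatography. The fallback sets out from 13 and 14 and makes lithium acylate 16 as before. It is precipitated from water with Me4NBr as the storable salt tetramethylammonium pentacarbonyl(2-methoxyprop-2-enoyl)chromate F1. This salt is acylated with acetyl bromide in CH2Cl2 at −40 °C to pentacarbonyl[acetoxy(1-methoxyethenyl)methylidene]chromium F2. Methanol then displaces acetate at the carbene carbon and gives 17, where the fallback comes back to the route; 17 is used at once without chromatography.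

Step 2. Site selectivity of the O-benzylation may be lost, with alkylation of the doubly chelated hydroxyl or tribenzylation. The fallback sets out from compound 1 and reverses the order of events. Benzyl bromide (2 equiv) and K2CO3 in DMF give 1-[2,4-bis(benzyloxy)-6-hydroxyphenyl]ethan-1-one F3, in which the single chelated hydroxyl stays free. Magnesium-mediated ortho-formylation (MgCl2, Et3N, paraformaldehyde, MeCN, reflux) then places the aldehyde on the only free position ortho to that hydroxyl. This comes back to the route at compound 4.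

**Further compounds**
F0 | step 10 | none | none
F1 | step 9 | tetramethylammonium pentacarbonyl(2-methoxyprop-2-enoyl)chromate | C[N+](C)(C)C.[O-]C(C(OC)=C)=[Cr](=C=O)(=C=O)(=C=O)(=C=O)=C=O
F2 | step 9 | pentacarbonyl[acetoxy(1-methoxyethenyl)methylidene]chromium | CC(=O)OC(C(OC)=C)=[Cr](=C=O)(=C=O)(=C=O)(=C=O)=C=O
F3 | step 2 | 1-[2,4-bis(benzyloxy)-6-hydroxyphenyl]ethan-1-one | CC(=O)c1c(O)cc(OCc2ccccc2)cc1OCc1ccccc1
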